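**Retrosynthetic overview**
- Last bond: the vinyl–butenolide α-carbon bond, by Stille coupling of a hydroxy epoxy vinylstannane (west part) with an α-bromo-γ-ylidenebutenolide polyene.
- The polyene is cut at its central disubstituted CH=CH (Julia–Kocienski): a benzothiazolyl sulfone carrying the acetylenic acetoxy ring plus a bromobutenolide trienal.
- Key disconnection: the exocyclic C=C of the γ-alkylidenebutenolide, made by an intermolecular vinylogous Mukaiyama aldol of 3-bromo-2-silyloxyfuran with a C5 enal, then E1cB dehydration.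
- Both carbocycles come from (−)-actinol through one common enol triflate (carbonylation, Sharpless epoxidation and Takai olefination for the west ring; Sonogashira coupling for the east ring).
- Ring order: the cyclohexane rings and the lactone are bought as rings; the only ring formed is the oxirane (step 5).

Assumption: the target is natural pyrrhoxanthin (3S,5R,6S,3′R; all-E chain; Z-ylidenebutenolide), and (4R,6R)-actinol is bought enantiopure.

**Common steps**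

Step 1
Reactants: 1 (4R,6R)-4-hydroxy-2,2,6-trimethylcyclohexan-1-one [(−)-actinol]
Product: 2 (4R,6R)-4-{[tert-butyl(dimethyl)silyl]oxy}-2,2,6-trimethylcyclohexan-1-one
Conditions: TBSCl, imidazole, DMF, rt
Reagents that add atoms: tert-butyldimethylsilyl chloride, CC(C)(C)[Si](C)(C)Cl
Why: Silyl ether protection of the unhindered secondary alcohol proceeds without touching either stereocentre.

Step 2
Reactants: 2 (4R,6R)-4-{[tert-butyl(dimethyl)silyl]oxy}-2,2,6-trimethylcyclohexan-1-one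
Product: 4 (4R)-4-{[tert-butyl(dimethyl)silyl]oxy}-2,6,6-trimethylcyclohex-1-en-1-yl trifluoromethanesulfonate, via lithium enolate 3 (not isolated)
Conditions: LiN(i-Pr)2, THF, −78 → 0 °C; PhNTf2, −78 °C → rt
Reagents that add atoms: N-phenylbis(trifluoromethanesulfonimide), FC(F)(F)S(=O)(=O)N(c1ccccc1)S(=O)(=O)C(F)(F)F
Why: The ketone has a single enolisable α-CH, so enolate formation and O-triflation (enol triflate formation) give one regioisomer; the C6 stereocentre is deliberately erased and C4 is untouched.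

**West part (epoxy vinylstannane)**

Step 3
Reactants: 4 (4R)-4-{[tert-butyl(dimethyl)silyl]oxy}-2,6,6-trimethylcyclohex-1-en-1-yl trifluoromethanesulfonate
Product: 5 methyl (4R)-4-{[tert-butyl(dimethyl)silyl]oxy}-2,6,6-trimethylcyclohex-1-ene-1-carboxylate
Conditions: Pd(OAc)2 (5 mol %), PPh3 (10 mol %), CO (1 atm), MeOH, Et3N, DMF, 60 °C
Reagents that add atoms: carbon monoxide, [C-]#[O+]; methanol, CO
Why: Palladium-catalysed alkoxycarbonylation of the vinyl triflate (oxidative addition, CO insertion, methanolysis) installs the exocyclic carbon on the tetrasubstituted alkene.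

Step 4
Reactants: 5 methyl (4R)-4-{[tert-butyl(dimethyl)silyl]oxy}-2,6,6-trimethylcyclohex-1-ene-1-carboxylate
Product: 6 [(4R)-4-{[tert-butyl(dimethyl)silyl]oxy}-2,6,6-trimethylcyclohex-1-en-1-yl]methanol
Conditions: i-Bu2AlH, CH2Cl2, −78 → 0 °C; aq. potassium sodium tartrate
Reagents that add atoms: none
Why: Hydride 1,2-reduction of the conjugated ester by i-Bu2AlH stops cleanly at the allylic alcohol.

Step 5
Reactants: 6 [(4R)-4-{[tert-butyl(dimethyl)silyl]oxy}-2,6,6-trimethylcyclohex-1-en-1-yl]methanol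
Product: 7 [(1R,4S,6R)-4-{[tert-butyl(dimethyl)silyl]oxy}-2,2,6-trimethyl-7-oxabicyclo[4.1.0]heptan-1-yl]methanol
Conditions: Ti(Oi-Pr)4 (20 mol %), D-(−)-diethyl tartrate (24 mol %), t-BuOOH, 4 Å MS, CH2Cl2, −20 °C
Reagents that add atoms: tert-butyl hydroperoxide, CC(C)(C)OO
Why: Sharpless asymmetric epoxidation with D-(−)-tartrate delivers the peroxide oxygen to the alkene face anti to the C4 silyloxy group, setting both epoxide carbons (carotenoid 5R,6S) under reagent control.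

Step 6
Reactants: 7 [(1R,4S,6R)-4-{[tert-butyl(dimethyl)silyl]oxy}-2,2,6-trimethyl-7-oxabicyclo[4.1.0]heptan-1-yl]methanol
Product: 8 (1S,4S,6R)-4-{[tert-butyl(dimethyl)silyl]oxy}-2,2,6-trimethyl-7-oxabicyclo[4.1.0]heptane-1-carbaldehyde
Conditions: SO3·pyridine, DMSO, Et3N, CH2Cl2, 0 °C
Reagents that add atoms: none
Why: Parikh–Doering oxidation is non-acidic, so the epoxide and silyl ether survive and the α-quaternary epoxy aldehyde cannot epimerise.

Step 7
Reactants: 8 (1S,4S,6R)-4-{[tert-butyl(dimethyl)silyl]oxy}-2,2,6-trimethyl-7-oxabicyclo[4.1.0]heptane-1-carbaldehyde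
Product: 9 (1S,4S,6R)-4-{[tert-butyl(dimethyl)silyl]oxy}-1-[(E)-2-iodoethenyl]-2,2,6-trimethyl-7-oxabicyclo[4.1.0]heptane
Conditions: CrCl2, CHI3, THF, 0 °C → rt
Reagents that add atoms: iodoform, IC(I)I
Why: Takai olefination (geminal dichromium species from CHI3 and CrCl2) converts the hindered aldehyde into the (E)-iodoalkene with high E selectivity and tolerates the epoxide.

Step 8
Reactants: 9 (1S,4S,6R)-4-{[tert-butyl(dimethyl)silyl]oxy}-1-[(E)-2-iodoethenyl]-2,2,6-trimethyl-7-oxabicyclo[4.1.0]heptane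
Product: 11 tributyl{(E)-2-[(1S,4S,6R)-4-{[tert-butyl(dimethyl)silyl]oxy}-2,2,6-trimethyl-7-oxabicyclo[4.1.0]heptan-1-yl]ethenyl}stannane, via vinyllithium 10 (not isolated)
Conditions: t-BuLi (2.1 equiv), Et2O, −78 °C; Bu3SnCl, −78 °C → rt
Reagents that add atoms: tributyltin chloride, CCCC[Sn](Cl)(CCCC)CCCC
Why: Lithium–iodine exchange occurs with retention of alkene geometry, and stannylation of the vinyllithium is faster than any attack on the tetrasubstituted epoxide at −78 °C.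

Step 9
Reactants: 11 tributyl{(E)-2-[(1S,4S,6R)-4-{[tert-butyl(dimethyl)silyl]oxy}-2,2,6-trimethyl-7-oxabicyclo[4.1.0]heptan-1-yl]ethenyl}stannane
Product: 12 (1R,3S,6S)-1,5,5-trimethyl-6-[(E)-2-(tributylstannyl)ethenyl]-7-oxabicyclo[4.1.0]heptan-3-ol
Conditions: Bu4NF, THF, rt
Reagents that add atoms: none
Why: Fluoride-mediated desilylation frees the secondary alcohol, while the vinylstannane and epoxide are inert to Bu4NF.

**East part (acetylenic sulfone)**

Step 10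
Reactants: 4 (4R)-4-{[tert-butyl(dimethyl)silyl]oxy}-2,6,6-trimethylcyclohex-1-en-1-yl trifluoromethanesulfonate; 13 (2E)-3-methylpent-2-en-4-yn-1-ol
Product: 14 (2E)-5-[(4R)-4-{[tert-butyl(dimethyl)silyl]oxy}-2,6,6-trimethylcyclohex-1-en-1-yl]-3-methylpent-2-en-4-yn-1-ol
Conditions: Pd(PPh3)4 (5 mol %), CuI (10 mol %), Et2NH, DMF, rt → 50 °C
Reagents that add atoms: none
Why: Sonogashira coupling of the vinyl triflate with the terminal alkyne fixes the ring double bond where the triflate was (no dehydration needed) and keeps the E-enyne geometry and the C4 configuration.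

Step 11
Reactants: 14 (2E)-5-[(4R)-4-{[tert-butyl(dimethyl)silyl]oxy}-2,6,6-trimethylcyclohex-1-en-1-yl]-3-methylpent-2-en-4-yn-1-ol
Product: 15 (2E)-5-[(4R)-4-{[tert-butyl(dimethyl)silyl]oxy}-2,6,6-trimethylcyclohex-1-en-1-yl]-3-methylpent-2-en-4-ynal
Conditions: MnO2, CH2Cl2, rt
Reagents that add atoms: none
Why: MnO2 allylic oxidation converts only the allylic alcohol to the enal and leaves the silyl ether and enyne untouched.

Step 12
Reactants: 15 (2E)-5-[(4R)-4-{[tert-butyl(dimethyl)silyl]oxy}-2,6,6-trimethylcyclohex-1-en-1-yl]-3-methylpent-2-en-4-ynal; 16 triethyl phosphonoacetate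
Product: 17 ethyl (2E,4E)-7-[(4R)-4-{[tert-butyl(dimethyl)silyl]oxy}-2,6,6-trimethylcyclohex-1-en-1-yl]-5-methylhepta-2,4-dien-6-ynoate
Conditions: LiCl, DBU, MeCN, rt
Reagents that add atoms: none
Why: Horner–Wadsworth–Emmons olefination under Masamune–Roush conditions forms the new disubstituted alkene E-selectively with a base mild enough to preserve the enynal geometry.

Step 13
Reactants: 17 ethyl (2E,4E)-7-[(4R)-4-{[tert-butyl(dimethyl)silyl]oxy}-2,6,6-trimethylcyclohex-1-en-1-yl]-5-methylhepta-2,4-dien-6-ynoate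
Product: 18 (2E,4E)-7-[(4R)-4-{[tert-butyl(dimethyl)silyl]oxy}-2,6,6-trimethylcyclohex-1-en-1-yl]-5-methylhepta-2,4-dien-6-yn-1-ol
Conditions: i-Bu2AlH, CH2Cl2, −78 °C; aq. potassium sodium tartrate
Reagents that add atoms: none
Why: Hydride 1,2-reduction of the dienoate by i-Bu2AlH gives the primary allylic alcohol without touching the alkyne.

Step 14
Reactants: 18 (2E,4E)-7-[(4R)-4-{[tert-butyl(dimethyl)silyl]oxy}-2,6,6-trimethylcyclohex-1-en-1-yl]-5-methylhepta-2,4-dien-6-yn-1-ol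
Product: 19 2-{[(2E,4E)-7-[(4R)-4-{[tert-butyl(dimethyl)silyl]oxy}-2,6,6-trimethylcyclohex-1-en-1-yl]-5-methylhepta-2,4-dien-6-yn-1-yl]sulfanyl}-1,3-benzothiazole
Conditions: 2-mercaptobenzothiazole, PPh3, DIAD, THF, 0 °C → rt
Reagents that add atoms: 2-mercaptobenzothiazole, Sc1nc2ccccc2s1
Why: Mitsunobu thioetherification displaces the activated primary allylic hydroxyl by the acidic heteroaryl thiol in an SN2 sense.

Step 15
Reactants: 19 2-{[(2E,4E)-7-[(4R)-4-{[tert-butyl(dimethyl)silyl]oxy}-2,6,6-trimethylcyclohex-1-en-1-yl]-5-methylhepta-2,4-dien-6-yn-1-yl]sulfanyl}-1,3-benzothiazole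
Product: 20 (1R)-4-[(3E,5E)-7-(1,3-benzothiazol-2-ylsulfanyl)-3-methylhepta-3,5-dien-1-yn-1-yl]-3,5,5-trimethylcyclohex-3-en-1-ol
Conditions: Bu4NF, THF, rt
Reagents that add atoms: none
Why: Fluoride desilylation removes the TBS ether at the thioether stage, before the nucleophile-sensitive sulfone exists.

Step 16
Reactants: 20 (1R)-4-[(3E,5E)-7-(1,3-benzothiazol-2-ylsulfanyl)-3-methylhepta-3,5-dien-1-yn-1-yl]-3,5,5-trimethylcyclohex-3-en-1-ol
Product: 21 (1R)-4-[(3E,5E)-7-(1,3-benzothiazol-2-ylsulfanyl)-3-methylhepta-3,5-dien-1-yn-1-yl]-3,5,5-trimethylcyclohex-3-en-1-yl acetate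
Conditions: Ac2O, pyridine, DMAP (cat.), CH2Cl2, rt
Reagents that add atoms: acetic anhydride, CC(=O)OC(C)=O
Why: DMAP-catalysed acylation puts the acetate of the target on the only hydroxyl present, with retention at the carbinol carbon.

Step 17
Reactants: 21 (1R)-4-[(3E,5E)-7-(1,3-benzothiazol-2-ylsulfanyl)-3-methylhepta-3,5-dien-1-yn-1-yl]-3,5,5-trimethylcyclohex-3-en-1-yl acetate
Product: 22 (1R)-4-[(3E,5E)-7-(1,3-benzothiazol-2-ylsulfonyl)-3-methylhepta-3,5-dien-1-yn-1-yl]-3,5,5-trimethylcyclohex-3-en-1-yl acetate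
Conditions: (NH4)6Mo7O24·4H2O (10 mol %), 30 % H2O2, EtOH, 0 °C → rt
Reagents that add atoms: hydrogen peroxide, OO
Why: Molybdate-catalysed sulfide-to-sulfone oxidation is chemoselective for sulfur over the conjugated alkenes and the acetate.

**Butenolide part and key aldol**

Step 18
Reactants: 23 furan-2(5H)-one
Product: 25 3-bromofuran-2(5H)-one, via trans-dibromolactone 24 (not isolated)
Conditions: Br2, CH2Cl2, 0 °C → rt; Et3N, 0 °C
Reagents that add atoms: bromine, BrBr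
Why: Bromine addition followed by dehydrobromination (addition–elimination: Et3N removes the acidic α-H and the β-bromide leaves) gives the α-bromobutenolide regioselectively.

Step 19
Reactants: 25 3-bromofuran-2(5H)-one
Product: 26 [(3-bromofuran-2-yl)oxy]tri(propan-2-yl)silane
Conditions: TIPSOTf, Et3N, CH2Cl2, 0 °C
Reagents that add atoms: triisopropylsilyl trifluoromethanesulfonate, CC(C)[Si](OS(=O)(=O)C(F)(F)F)(C(C)C)C(C)C
Why: Soft enolisation (silyl enol ether formation) aromatises the butenolide to the 2-silyloxyfuran nucleophile.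

Step 20
Reactants: 27 {[tert-butyl(dimethyl)silyl]oxy}acetaldehyde; 28 2-(triphenyl-λ5-phosphanylidene)propanal
Product: 29 (2E)-4-{[tert-butyl(dimethyl)silyl]oxy}-2-methylbut-2-enal
Conditions: toluene, 80 °C
Reagents that add atoms: none
Why: Wittig olefination with the stabilised formyl ylide gives the (E)-trisubstituted enal selectively.

Step 21
Reactants: 26 [(3-bromofuran-2-yl)oxy]tri(propan-2-yl)silane; 29 (2E)-4-{[tert-butyl(dimethyl)silyl]oxy}-2-methylbut-2-enal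
Product: 30 3-bromo-5-[(2E)-4-{[tert-butyl(dimethyl)silyl]oxy}-1-hydroxy-2-methylbut-2-en-1-yl]furan-2(5H)-one (diastereomer mixture)
Conditions: BF3·OEt2, CH2Cl2, −78 °C; H2O
Reagents that add atoms: none
Why: In this vinylogous Mukaiyama aldol addition the γ-carbon (C5) of the silyloxyfuran attacks the BF3-activated aldehyde 1,2 to form the key C–C bond; the two new stereocentres arise as a mixture that does not matter because both are destroyed in step 22.

Step 22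
Reactants: 30 3-bromo-5-[(2E)-4-{[tert-butyl(dimethyl)silyl]oxy}-1-hydroxy-2-methylbut-2-en-1-yl]furan-2(5H)-one
Product: 32 (5Z)-3-bromo-5-[(2E)-4-{[tert-butyl(dimethyl)silyl]oxy}-2-methylbut-2-en-1-ylidene]furan-2(5H)-one, via allylic acetate 31 (not isolated)
Conditions: Ac2O, Et3N, DMAP (cat.), CH2Cl2, 0 °C; then DBU, 0 °C → rt
Reagents that add atoms: none
Why: Acetylation then E1cB elimination through the 2-oxidofuran converges both diastereomers on the conjugated γ-alkylidenebutenolide, with the thermodynamically favoured Z isomer (chain syn to the ring oxygen, away from C4–H) predominating and purified by chromatography.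

Step 23
Reactants: 32 (5Z)-3-bromo-5-[(2E)-4-{[tert-butyl(dimethyl)silyl]oxy}-2-methylbut-2-en-1-ylidene]furan-2(5H)-one
Product: 33 (5Z)-3-bromo-5-[(2E)-4-hydroxy-2-methylbut-2-en-1-ylidene]furan-2(5H)-one
Conditions: HF·pyridine, pyridine/THF, 0 °C → rt
Reagents that add atoms: none
Why: Buffered HF desilylation removes the primary TBS ether without opening the base-sensitive lactone.

Step 24
Reactants: 33 (5Z)-3-bromo-5-[(2E)-4-hydroxy-2-methylbut-2-en-1-ylidene]furan-2(5H)-one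
Product: 34 (2E)-4-[(2Z)-4-bromo-5-oxofuran-2(5H)-ylidene]-3-methylbut-2-enal
Conditions: MnO2, CH2Cl2, rt
Reagents that add atoms: none
Why: MnO2 allylic oxidation gives the trienal under neutral conditions that do not isomerise the Z-ylidene.

**Fragment union**

Step 25
Reactants: 34 (2E)-4-[(2Z)-4-bromo-5-oxofuran-2(5H)-ylidene]-3-methylbut-2-enal; 22 (1R)-4-[(3E,5E)-7-(1,3-benzothiazol-2-ylsulfonyl)-3-methylhepta-3,5-dien-1-yn-1-yl]-3,5,5-trimethylcyclohex-3-en-1-yl acetate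
Product: 36 (1R)-4-[(3E,5E,7E,9E)-11-[(2Z)-4-bromo-5-oxofuran-2(5H)-ylidene]-3,10-dimethylundeca-3,5,7,9-tetraen-1-yn-1-yl]-3,5,5-trimethylcyclohex-3-en-1-yl acetate, via 7Z-isomer 35 (not isolated)
Conditions: NaN(SiMe3)2, THF, −78 °C (base added last); then C6H6, rt, 3 d
Reagents that add atoms: none
Why: Julia–Kocienski olefination under Barbier conditions builds the central CH=CH as a Z-rich mixture, and this disubstituted cis bond of the conjugated polyene equilibrates thermally to the all-E isomer on standing in benzene.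

Step 26
Reactants: 36 (1R)-4-[(3E,5E,7E,9E)-11-[(2Z)-4-bromo-5-oxofuran-2(5H)-ylidene]-3,10-dimethylundeca-3,5,7,9-tetraen-1-yn-1-yl]-3,5,5-trimethylcyclohex-3-en-1-yl acetate; 12 (1R,3S,6S)-1,5,5-trimethyl-6-[(E)-2-(tributylstannyl)ethenyl]-7-oxabicyclo[4.1.0]heptan-3-ol
Product: 37 pyrrhoxanthin (CNP0337675.1)
Conditions: Pd2(dba)3·CHCl3 (5 mol %), AsPh3 (40 mol %), DMF, 25–40 °C, dark
Reagents that add atoms: none
Why: Stille cross-coupling of the activated α-bromobutenolide with the (E)-vinylstannane runs under neutral conditions with retention of both alkene geometries and tolerates the free alcohol, epoxide, acetate and polyene.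

**Compound list**

1 | (4R,6R)-4-hydroxy-2,2,6-trimethylcyclohexan-1-one, (−)-actinol | O[C@@H]1C[C@@H](C)C(=O)C(C)(C)C1 | starting material
2 | (4R,6R)-4-{[tert-butyl(dimethyl)silyl]oxy}-2,2,6-trimethylcyclohexan-1-one | CC(C)(C)[Si](C)(C)O[C@@H]1C[C@@H](C)C(=O)C(C)(C)C1 | intermediate
3 | lithium (4R)-4-{[tert-butyl(dimethyl)silyl]oxy}-2,6,6-trimethylcyclohex-1-en-1-olate | CC(C)(C)[Si](C)(C)O[C@@H]1CC(C)=C(O[Li])C(C)(C)C1 | intermediate
4 | (4R)-4-{[tert-butyl(dimethyl)silyl]oxy}-2,6,6-trimethylcyclohex-1-en-1-yl trifluoromethanesulfonate | CC(C)(C)[Si](C)(C)O[C@@H]1CC(C)=C(OS(=O)(=O)C(F)(F)F)C(C)(C)C1 | intermediate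
5 | methyl (4R)-4-{[tert-butyl(dimethyl)silyl]oxy}-2,6,6-trimethylcyclohex-1-ene-1-carboxylate | COC(=O)C1=C(C)C[C@@H](O[Si](C)(C)C(C)(C)C)CC1(C)C | intermediate
6 | [(4R)-4-{[tert-butyl(dimethyl)silyl]oxy}-2,6,6-trimethylcyclohex-1-en-1-yl]methanol | OCC1=C(C)C[C@@H](O[Si](C)(C)C(C)(C)C)CC1(C)C | intermediate
7 | [(1R,4S,6R)-4-{[tert-butyl(dimethyl)silyl]oxy}-2,2,6-trimethyl-7-oxabicyclo[4.1.0]heptan-1-yl]methanol | OC[C@@]12O[C@]1(C)C[C@@H](O[Si](C)(C)C(C)(C)C)CC2(C)C | intermediate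
8 | (1S,4S,6R)-4-{[tert-butyl(dimethyl)silyl]oxy}-2,2,6-trimethyl-7-oxabicyclo[4.1.0]heptane-1-carbaldehyde | O=C[C@@]12O[C@]1(C)C[C@@H](O[Si](C)(C)C(C)(C)C)CC2(C)C | intermediate
9 | (1S,4S,6R)-4-{[tert-butyl(dimethyl)silyl]oxy}-1-[(E)-2-iodoethenyl]-2,2,6-trimethyl-7-oxabicyclo[4.1.0]heptane | I/C=C/[C@@]12O[C@]1(C)C[C@@H](O[Si](C)(C)C(C)(C)C)CC2(C)C | intermediate
10 | {(E)-2-[(1S,4S,6R)-4-{[tert-butyl(dimethyl)silyl]oxy}-2,2,6-trimethyl-7-oxabicyclo[4.1.0]heptan-1-yl]ethenyl}lithium | [Li]/C=C/[C@@]12O[C@]1(C)C[C@@H](O[Si](C)(C)C(C)(C)C)CC2(C)C | intermediate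
11 | tributyl{(E)-2-[(1S,4S,6R)-4-{[tert-butyl(dimethyl)silyl]oxy}-2,2,6-trimethyl-7-oxabicyclo[4.1.0]heptan-1-yl]ethenyl}stannane | CCCC[Sn](CCCC)(CCCC)/C=C/[C@@]12O[C@]1(C)C[C@@H](O[Si](C)(C)C(C)(C)C)CC2(C)C | intermediate
12 | (1R,3S,6S)-1,5,5-trimethyl-6-[(E)-2-(tributylstannyl)ethenyl]-7-oxabicyclo[4.1.0]heptan-3-ol | CCCC[Sn](CCCC)(CCCC)/C=C/[C@@]12O[C@]1(C)C[C@@H](O)CC2(C)C | intermediate
13 | (2E)-3-methylpent-2-en-4-yn-1-ol | C#C/C(C)=C/CO | starting material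
14 | (2E)-5-[(4R)-4-{[tert-butyl(dimethyl)silyl]oxy}-2,6,6-trimethylcyclohex-1-en-1-yl]-3-methylpent-2-en-4-yn-1-ol | CC(C)(C)[Si](C)(C)O[C@@H]1CC(C)=C(C#C/C(C)=C/CO)C(C)(C)C1 | intermediate
15 | (2E)-5-[(4R)-4-{[tert-butyl(dimethyl)silyl]oxy}-2,6,6-trimethylcyclohex-1-en-1-yl]-3-methylpent-2-en-4-ynal | CC(C)(C)[Si](C)(C)O[C@@H]1CC(C)=C(C#C/C(C)=C/C=O)C(C)(C)C1 | intermediate
16 | triethyl phosphonoacetate | CCOC(=O)CP(=O)(OCC)OCC | starting material
17 | ethyl (2E,4E)-7-[(4R)-4-{[tert-butyl(dimethyl)silyl]oxy}-2,6,6-trimethylcyclohex-1-en-1-yl]-5-methylhepta-2,4-dien-6-ynoate | CC(C)(C)[Si](C)(C)O[C@@H]1CC(C)=C(C#C/C(C)=C/C=C/C(=O)OCC)C(C)(C)C1 | intermediate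
18 | (2E,4E)-7-[(4R)-4-{[tert-butyl(dimethyl)silyl]oxy}-2,6,6-trimethylcyclohex-1-en-1-yl]-5-methylhepta-2,4-dien-6-yn-1-ol | CC(C)(C)[Si](C)(C)O[C@@H]1CC(C)=C(C#C/C(C)=C/C=C/CO)C(C)(C)C1 | intermediate
19 | 2-{[(2E,4E)-7-[(4R)-4-{[tert-butyl(dimethyl)silyl]oxy}-2,6,6-trimethylcyclohex-1-en-1-yl]-5-methylhepta-2,4-dien-6-yn-1-yl]sulfanyl}-1,3-benzothiazole | CC(C)(C)[Si](C)(C)O[C@@H]1CC(C)=C(C#C/C(C)=C/C=C/CSc2nc3ccccc3s2)C(C)(C)C1 | intermediate
20 | (1R)-4-[(3E,5E)-7-(1,3-benzothiazol-2-ylsulfanyl)-3-methylhepta-3,5-dien-1-yn-1-yl]-3,5,5-trimethylcyclohex-3-en-1-ol | O[C@@H]1CC(C)=C(C#C/C(C)=C/C=C/CSc2nc3ccccc3s2)C(C)(C)C1 | intermediate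
21 | (1R)-4-[(3E,5E)-7-(1,3-benzothiazol-2-ylsulfanyl)-3-methylhepta-3,5-dien-1-yn-1-yl]-3,5,5-trimethylcyclohex-3-en-1-yl acetate | CC(=O)O[C@@H]1CC(C)=C(C#C/C(C)=C/C=C/CSc2nc3ccccc3s2)C(C)(C)C1 | intermediate
22 | (1R)-4-[(3E,5E)-7-(1,3-benzothiazol-2-ylsulfonyl)-3-methylhepta-3,5-dien-1-yn-1-yl]-3,5,5-trimethylcyclohex-3-en-1-yl acetate | CC(=O)O[C@@H]1CC(C)=C(C#C/C(C)=C/C=C/CS(=O)(=O)c2nc3ccccc3s2)C(C)(C)C1 | intermediate
23 | furan-2(5H)-one | O=C1OCC=C1 | starting material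
24 | trans-3,4-dibromodihydrofuran-2(3H)-one (racemic; one enantiomer drawn) | Br[C@H]1[C@H](Br)COC1=O | intermediate
25 | 3-bromofuran-2(5H)-one | O=C1OCC=C1Br | intermediate
26 | [(3-bromofuran-2-yl)oxy]tri(propan-2-yl)silane | CC(C)[Si](C(C)C)(C(C)C)Oc1occc1Br | intermediate
27 | {[tert-butyl(dimethyl)silyl]oxy}acetaldehyde | CC(C)(C)[Si](C)(C)OCC=O | starting material
28 | 2-(triphenyl-λ5-phosphanylidene)propanal | CC(C=O)=P(c1ccccc1)(c1ccccc1)c1ccccc1 | starting material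
29 | (2E)-4-{[tert-butyl(dimethyl)silyl]oxy}-2-methylbut-2-enal | CC(C)(C)[Si](C)(C)OC/C=C(C)/C=O | intermediate
30 | 3-bromo-5-[(2E)-4-{[tert-butyl(dimethyl)silyl]oxy}-1-hydroxy-2-methylbut-2-en-1-yl]furan-2(5H)-one (racemic diastereomer mixture at the two sp3 centres) | CC(C)(C)[Si](C)(C)OC/C=C(C)/C(O)C1OC(=O)C(Br)=C1 | intermediate
31 | (2E)-1-(4-bromo-5-oxo-2,5-dihydrofuran-2-yl)-4-{[tert-butyl(dimethyl)silyl]oxy}-2-methylbut-2-en-1-yl acetate (diastereomer mixture) | CC(C)(C)[Si](C)(C)OC/C=C(C)/C(OC(C)=O)C1OC(=O)C(Br)=C1 | intermediate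
32 | (5Z)-3-bromo-5-[(2E)-4-{[tert-butyl(dimethyl)silyl]oxy}-2-methylbut-2-en-1-ylidene]furan-2(5H)-one | CC(C)(C)[Si](C)(C)OC/C=C(C)/C=C1C=C(Br)C(=O)O/1 | intermediate
33 | (5Z)-3-bromo-5-[(2E)-4-hydroxy-2-methylbut-2-en-1-ylidene]furan-2(5H)-one | OC/C=C(C)/C=C1C=C(Br)C(=O)O/1 | intermediate
34 | (2E)-4-[(2Z)-4-bromo-5-oxofuran-2(5H)-ylidene]-3-methylbut-2-enal | O=C/C=C(C)/C=C1C=C(Br)C(=O)O/1 | intermediate
35 | (1R)-4-[(3E,5E,7Z,9E)-11-[(2Z)-4-bromo-5-oxofuran-2(5H)-ylidene]-3,10-dimethylundeca-3,5,7,9-tetraen-1-yn-1-yl]-3,5,5-trimethylcyclohex-3-en-1-yl acetate | CC(=O)O[C@@H]1CC(C)=C(C#C/C(C)=C/C=C/C=C\C=C(C)\C=C2C=C(Br)C(=O)O\2)C(C)(C)C1 | intermediate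
36 | (1R)-4-[(3E,5E,7E,9E)-11-[(2Z)-4-bromo-5-oxofuran-2(5H)-ylidene]-3,10-dimethylundeca-3,5,7,9-tetraen-1-yn-1-yl]-3,5,5-trimethylcyclohex-3-en-1-yl acetate | CC(=O)O[C@@H]1CC(C)=C(C#C/C(C)=C/C=C/C=C/C=C(C)/C=C2C=C(Br)C(=O)O/2)C(C)(C)C1 | intermediate
37 | pyrrhoxanthin, (1R)-4-[(3E,5E,7E,9E)-11-[(2Z)-4-{(E)-2-[(1S,4S,6R)-4-hydroxy-2,2,6-trimethyl-7-oxabicyclo[4.1.0]heptan-1-yl]ethenyl}-5-oxofuran-2(5H)-ylidene]-3,10-dimethylundeca-3,5,7,9-tetraen-1-yn-1-yl]-3,5,5-trimethylcyclohex-3-en-1-yl acetate | CC(=O)O[C@@H]1CC(C)=C(C#C/C(C)=C/C=C/C=C/C=C(C)/C=C2C=C(/C=C/[C@@]34O[C@]3(C)C[C@@H](O)CC4(C)C)C(=O)O/2)C(C)(C)C1 | target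

**Totals**

Total step count: 26.
Longest linear sequence: 12 steps (1 → 2 → 4 → 14 → 15 → 17 → 18 → 19 → 20 → 21 → 22 → 36 → 37; steps 1, 2, 10–17, 25, 26).

**Three steps most likely to fail**

Step 5 (Sharpless epoxidation of a hindered tetrasubstituted allylic alcohol). The ring may erode reagent control or slow the reaction.

Step 21 (BF3-mediated vinylogous Mukaiyama aldol). Silyloxyfuran 26 is moisture-labile, and γ- and 1,2-selectivity with the enal are not guaranteed. The fallback is a one-flask soft-enolisation aldol–elimination and sets out from 25 together with 29. TBSOTf (2.2 equiv) and i-Pr2NEt in CH2Cl2 silylate 25 in situ to [(3-bromofuran-2-yl)oxy](tert-butyl)dimethylsilane F1. F1 adds through its γ-carbon to the TBSOTf-activated aldehyde to give 3-bromo-5-[(2E)-1,4-bis{[tert-butyl(dimethyl)silyl]oxy}-2-methylbut-2-en-1-yl]furan-2(5H)-one F2. DBU then expels silanolate by E1cB elimination, and the route is rejoined at 32 without passing through 26, 30 or 31.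

Step 25 (Julia–Kocienski olefination on the α-bromo-ylidenebutenolide aldehyde). The sulfone anion may attack the bromobutenolide conjugatively, and the E/Z outcome may be poor. The fallback inverts the order of fragment union and sets out from 34. Stille coupling of 34 with 12 (Pd2(dba)3, AsPh3, DMF) gives (2E)-4-[(2Z)-4-{(E)-2-[(1S,4S,6R)-4-hydroxy-2,2,6-trimethyl-7-oxabicyclo[4.1.0]heptan-1-yl]ethenyl}-5-oxofuran-2(5H)-ylidene]-3-methylbut-2-enal F3. Julia–Kocienski olefination of F3 with 22 (NaN(SiMe3)2, 2.2 equiv, THF, −78 °C; then C6H6, rt) arrives directly at 37, so the sulfone anion never meets a C–Br bond.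

**Further compounds**

F1 | step 21 | [(3-bromofuran-2-yl)oxy](tert-butyl)dimethylsilane | CC(C)(C)[Si](C)(C)Oc1occc1Br
F2 | step 21 | 3-bromo-5-[(2E)-1,4-bis{[tert-butyl(dimethyl)silyl]oxy}-2-methylbut-2-en-1-yl]furan-2(5H)-one | CC(C)(C)[Si](C)(C)OC/C=C(C)/C(O[Si](C)(C)C(C)(C)C)C1OC(=O)C(Br)=C1
F3 | step 25 | (2E)-4-[(2Z)-4-{(E)-2-[(1S,4S,6R)-4-hydroxy-2,2,6-trimethyl-7-oxabicyclo[4.1.0]heptan-1-yl]ethenyl}-5-oxofuran-2(5H)-ylidene]-3-methylbut-2-enal | O=C/C=C(C)/C=C1C=C(/C=C/[C@@]23O[C@]2(C)C[C@@H](O)CC3(C)C)C(=O)O/1
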